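The three-carbon bridge C9–C11–C12 is disconnected from both bridgeheads, C8 and C13, of the bicyclo[3.2.1]octane formed by rings C and D. In the forward direction an oxyallyl cation spanning C9–C11–C12, generated from a bromoacetonyl arm on C10, adds across C8 and C13 of a 2-silyloxycyclopentadiene (the future ring D) attached to C6. This intramolecular (4+3) cycloaddition closes rings B and C, sets C8, C9 and C13, and leaves C11 and C16 as differentiated carbonyl groups. The precursor is a fully substituted ring A, made from methyl benzoate by Birch alkylation and enzymatic desymmetrisation, which carries the two arms trans on C10 and C5.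

Key step: step 12

Remark: atoms carry gibberellane numbering. β is the face of ring A that carries C18 and H5 in the target, as in the customary gibberellin drawing, and α is the opposite face. C6 is carried as a mixture of epimers in compounds 15 to 21 (SMILES written without configuration at C6) and is fixed in step 14. TBS stands for tert-butyldimethylsilyl.

Step 1
Reactants: 1 methyl benzoate; 2 2,3-dichloropropene
Product: 3 methyl 1-(2-chloroallyl)cyclohexa-2,5-diene-1-carboxylate
Conditions: Li (2.1 equiv), NH3(l)/THF, t-BuOH (1 equiv), −78 °C; then 2, −78 °C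
Reagents that add atoms: none
Why: Birch reductive alkylation: the ester dienolate formed by two-electron reduction is alkylated at the ipso carbon by the allylic chloride (the vinylic chloride is inert), which creates the still prochiral quaternary C10.

Step 2
Reactants: 3 methyl 1-(2-chloroallyl)cyclohexa-2,5-diene-1-carboxylate
Product: 4 methyl 1-(2-chloroallyl)-4-oxocyclohexa-2,5-diene-1-carboxylate
Conditions: CrO3, 3,5-dimethylpyrazole, CH2Cl2, −20 °C
Reagents that add atoms: chromium trioxide O=[Cr](=O)=O
Why: Allylic oxidation of the doubly allylic CH2 (C3) of the 1,4-diene should give the cross-conjugated dienone, a standard follow-up of Birch alkylation products.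

Step 3
Reactants: 4 methyl 1-(2-chloroallyl)-4-oxocyclohexa-2,5-diene-1-carboxylate
Product: 5 methyl (R)-1-(2-chloroallyl)-4-oxocyclohex-2-ene-1-carboxylate
Conditions: ene-reductase (Old Yellow Enzyme family), NADP+ (cat.), alcohol dehydrogenase, i-PrOH, phosphate buffer pH 7/DMSO, 30 °C
Reagents that add atoms: none
Why: Enzymatic asymmetric conjugate reduction desymmetrises the prochiral 4,4-disubstituted dienone by reducing one enantiotopic C=C (C1=C2), which makes C10 stereogenic (R, enzyme chosen for this sense); the hindered enone product should not be reduced further.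

Step 4
Reactants: 5 methyl (R)-1-(2-chloroallyl)-4-oxocyclohex-2-ene-1-carboxylate
Product: 6 methyl (R)-1-(2-chloroallyl)-3-iodo-4-oxocyclohex-2-ene-1-carboxylate
Conditions: I2, pyridine, CH2Cl2, 0 °C to rt
Reagents that add atoms: iodine II
Why: α-Iodination of the enone by pyridine conjugate addition, iodination of the enolate and elimination should place iodine on C4.

Step 5
Reactants: 6 methyl (R)-1-(2-chloroallyl)-3-iodo-4-oxocyclohex-2-ene-1-carboxylate
Product: 7 dimethyl (R)-1-(2-chloroallyl)-4-oxocyclohex-2-ene-1,3-dicarboxylate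
Conditions: Pd(OAc)2 (5 mol%), PPh3, CO (1 atm), MeOH, Et3N, DMF, 50 °C
Reagents that add atoms: carbon monoxide [C-]#[O+]; methanol CO
Why: Palladium-catalysed methoxycarbonylation of the alkenyl iodide installs C19, and the vinylic chloride should not react under these mild conditions.

Step 6
Reactants: 7 dimethyl (R)-1-(2-chloroallyl)-4-oxocyclohex-2-ene-1,3-dicarboxylate; 8 tert-butyl[(1-methoxyvinyl)oxy]dimethylsilane
Product: 10 enol triester, via silyl enol ether 9 (not isolated)
Conditions: Cu(OTf)2 (10 mol%), t-Bu-box ligand (antipode matched to 7), CH2Cl2, −78 to −40 °C; then 1 M HCl, THF, rt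
Reagents that add atoms: none
Why: Mukaiyama–Michael addition to the copper-chelated alkylidene β-keto ester with silyl transfer to the enolate oxygen: the ketene acetal should attack C5 anti to the pseudoaxial 2-chloroallyl group on C10 (cis to the C10 ester), a preference reinforced by the matched box ligand, which sets C5, and acid then cleaves the silyl enol ether.

Step 7
Reactants: 10 enol triester
Product: 11 ring A keto triester (3-oxo; 4β-methyl; 4α-CO2Me; 5α-CH2CO2Me; 10α-CO2Me; 10β-(2-chloroallyl))
Conditions: K2CO3, MeI, acetone, 50 °C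
Reagents that add atoms: iodomethane CI
Why: C-Alkylation of the β-keto ester enolate should occur on the face away from the neighbouring C5 side chain, so that the new methyl is β and the C19 ester α (quaternary C4 by 1,2-induction).

Step 8
Reactants: 11 ring A keto triester
Product: 12 hydroxy triester (3β-OH)
Conditions: LiBH(s-Bu)3 (L-Selectride), THF, −78 °C; aq. NH4Cl
Reagents that add atoms: none
Why: Bulky-hydride ketone reduction: in the chair that holds both α esters axial the reagent attacks C3 along the equatorial trajectory, which should give the axial 3β alcohol and leave the esters untouched.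

Step 9
Reactants: 12 hydroxy triester (3β-OH)
Product: 13 silyl ether triester (3β-OTBS)
Conditions: TBSOTf, 2,6-lutidine, CH2Cl2, 0 °C
Reagents that add atoms: tert-butyldimethylsilyl triflate CC(C)(C)[Si](C)(C)OS(=O)(=O)C(F)(F)F
Why: Silyl triflate silylation protects the hindered axial alcohol against the bases and cations used later.

Step 10
Reactants: 13 silyl ether triester (3β-OTBS); 14 3-ethoxycyclopent-2-en-1-one
Product: 16 cyclopentenone (3-oxocyclopent-1-enyl group on C6; C6 epimers), via hydroxy enol ether adduct 15 (not isolated)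
Conditions: LiN(i-Pr)2 (1.1 equiv), THF, −78 °C; 14, −78 to −40 °C; then 1 M HCl, THF, 0 °C to rt
Reagents that add atoms: water O
Why: Stork–Danheiser sequence: the only enolisable ester (C7) forms its lithium enolate, which adds 1,2 to the vinylogous ester, and acid hydrolysis with loss of water and ethanol should give the 3-substituted cyclopentenone (C6 is not controlled here).

Step 11
Reactants: 16 cyclopentenone
Product: 17 bromomethyl ketone (BrCH2–CO–CH2 arm on C10)
Conditions: NBS (1.1 equiv), MeCN/H2O 4:1, 0 °C
Reagents that add atoms: N-bromosuccinimide O=C1CCC(=O)N1Br; water O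
Why: Oxidative hydrolysis of the vinyl chloride: bromonium formation at the terminal carbon, capture by water at the chlorine-bearing carbon and loss of HCl should give the α-bromo ketone, while the electron-poor enone C=C is inert to NBS.

Step 12
Reactants: 17 bromomethyl ketone
Product: 19 tetracyclic (4+3) adduct (11-ketone; C15=C16 silyl enol ether), via silyloxydiene 18 (not isolated)
Conditions: TBSOTf (1.05 equiv), Et3N, CH2Cl2, −78 °C; then LiClO4 (3 M in Et2O), Et3N, 0.005 M, −20 °C to rt
Reagents that add atoms: tert-butyldimethylsilyl triflate CC(C)(C)[Si](C)(C)OS(=O)(=O)C(F)(F)F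
Why: Soft enolisation of the more Lewis-basic cyclopentenone at C13 gives the cross-conjugated 2-silyloxydiene 18, after which Et3N in ethereal LiClO4 enolises the bromo ketone toward C9 and ionises bromide to a lithium-bound oxyallyl cation C9–C11–C12 that adds across C8 and C13 in a concerted but asynchronous cycloaddition of the four-electron diene with the two-electron allyl cation (closest known type: the base-mediated intramolecular oxyallyl cation (4+3) cycloaddition onto a tethered cyclopentadiene or furan). The seven-membered ring C8–C9–C11–C12–C13–C16–C15 closes in the (4+3) mode and, together with the C14 bridge, contains ring C of the bicyclo[3.2.1]octene, while ring B closes as a five-membered ring through the three-atom tether C10–C5–C6. C8 and C13 are set together because the cation bonds to one face of the planar diene, and C9 is set relative to C8 by the Z (W-shaped) oxyallyl reacting in the extended transition state, which places C10 axial on the new six-membered ring and H9 syn to the C15–C16 bridge. The face is chosen by ring A, whose C5 and C10 arms are trans-diequatorial, and lithium chelation between the oxyallyl oxygen and the axial C10 ester should turn C11 to the α face, cis to C20. The step needs chemoselective dienol ether formation and regiocontrol, which rest on the bromo ketone being too weakly basic to be silylated at −78 °C and on the fact that only bonding of C9 to C8 gives a five-membered ring. C11 emerges as a ketone and C16 as a silyl enol ether, so the two carbonyl positions stay differentiated.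

Step 13
Reactants: 19 tetracyclic (4+3) adduct
Product: 21 deoxygenated silyl enol ether (C11 methylene), via tosylhydrazone 20 (not isolated)
Conditions: TsNHNH2, THF, 4 Å MS, 45 °C; then catecholborane, CHCl3, 0 °C; NaOAc·3H2O, 60 °C
Reagents that add atoms: none
Why: Tosylhydrazone reduction (Caglioti type): the only free ketone (C11) condenses with the hydrazide, hydride adds to C=N, and acetate triggers loss of sulfinate and dinitrogen to leave the C11 methylene, with C16 still masked.

Step 14
Reactants: 21 deoxygenated silyl enol ether (C11 methylene)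
Product: 22 nor-ketone triester (16-oxo-17-nor; 6β ester; 3β-OTBS)
Conditions: NaOMe, MeOH, 60 °C
Reagents that add atoms: none
Why: Methoxide cleaves the silyl enol ether to the C16 ketone and equilibrates the only epimerisable centre, C6 (α to the C7 ester), to the 6β ester, expected to be the more stable epimer because it is trans to the quaternary C4 on ring B.

Step 15
Reactants: 22 nor-ketone triester
Product: 23 silyl-protected trimethyl ester of the target
Conditions: Ph3PCH3Br, KOt-Bu, THF, 0 °C to rt
Reagents that add atoms: methyltriphenylphosphonium bromide C[P+](c1ccccc1)(c1ccccc1)c1ccccc1.[Br-]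
Why: Wittig methylenation of the bridged 16-ketone builds the exocyclic C16=C17 alkene, and a brief epimerisation at C6 by the ylide would return the same, more stable 6β ester.

Step 16
Reactants: 23 silyl-protected trimethyl ester of the target
Product: 24 trimethyl ester of the target (3β-OH)
Conditions: HF·pyridine, THF, 0 °C to rt
Reagents that add atoms: none
Why: Fluoride cleavage of the secondary silyl ether under mildly acidic conditions should avoid retro-aldol epimerisation at C3 and spare the exocyclic alkene.

Step 17
Reactants: 24 trimethyl ester of the target (3β-OH)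
Product: 25 target gibberellin (triacid)
Conditions: LiSPr, HMPA, rt to 50 °C; then aq. citric acid
Reagents that add atoms: none
Why: SN2 demethylation by thiolate at the O-methyl carbons should cleave all three esters, including the two on quaternary C4 and C10, without acyl attack, epimerisation or harm to the alkene.

Compound list
1 | methyl benzoate | COC(=O)c1ccccc1 | starting material
2 | 2,3-dichloropropene | C=C(Cl)CCl | starting material
3 | methyl 1-(2-chloroallyl)cyclohexa-2,5-diene-1-carboxylate | C=C(Cl)CC1(C(=O)OC)C=CCC=C1 | intermediate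
4 | methyl 1-(2-chloroallyl)-4-oxocyclohexa-2,5-diene-1-carboxylate | C=C(Cl)CC1(C(=O)OC)C=CC(=O)C=C1 | intermediate
5 | methyl (R)-1-(2-chloroallyl)-4-oxocyclohex-2-ene-1-carboxylate | C=C(Cl)C[C@]1(C(=O)OC)CCC(=O)C=C1 | intermediate
6 | methyl (R)-1-(2-chloroallyl)-3-iodo-4-oxocyclohex-2-ene-1-carboxylate | C=C(Cl)C[C@]1(C(=O)OC)CCC(=O)C(I)=C1 | intermediate
7 | dimethyl (R)-1-(2-chloroallyl)-4-oxocyclohex-2-ene-1,3-dicarboxylate | C=C(Cl)C[C@]1(C(=O)OC)CCC(=O)C(C(=O)OC)=C1 | intermediate
8 | tert-butyl[(1-methoxyvinyl)oxy]dimethylsilane (tert-butyldimethylsilyl ketene acetal of methyl acetate) | C=C(OC)O[Si](C)(C)C(C)(C)C | starting material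
9 | tert-butyldimethylsilyl enol ether of 10 (not isolated) | C=C(Cl)C[C@]1(C(=O)OC)CCC(O[Si](C)(C)C(C)(C)C)=C(C(=O)OC)[C@H]1CC(=O)OC | intermediate
10 | enol triester: dimethyl 1-(2-chloroallyl)-4-hydroxy-2-(2-methoxy-2-oxoethyl)cyclohex-3-ene-1,3-dicarboxylate, side chain on C5 α and cis to the C10 ester | C=C(Cl)C[C@]1(C(=O)OC)CCC(O)=C(C(=O)OC)[C@H]1CC(=O)OC | intermediate
11 | ring A keto triester: 3-oxo, 4β-methyl, 4α-CO2Me, 5α-CH2CO2Me, 10α-CO2Me, 10β-(2-chloroallyl) | C=C(Cl)C[C@]1(C(=O)OC)CCC(=O)[C@@](C)(C(=O)OC)[C@H]1CC(=O)OC | intermediate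
12 | hydroxy triester: 3β-OH (axial, cis to the 4-methyl), otherwise as 11 | C=C(Cl)C[C@]1(C(=O)OC)CC[C@H](O)[C@@](C)(C(=O)OC)[C@H]1CC(=O)OC | intermediate
13 | silyl ether triester: 3β-(tert-butyldimethylsilyloxy), otherwise as 12 | C=C(Cl)C[C@]1(C(=O)OC)CC[C@H](O[Si](C)(C)C(C)(C)C)[C@@](C)(C(=O)OC)[C@H]1CC(=O)OC | intermediate
14 | 3-ethoxycyclopent-2-en-1-one | CCOC1=CC(=O)CC1 | starting material
15 | hydroxy enol ether adduct: 3-ethoxy-1-hydroxycyclopent-2-enyl group on C6 (not isolated; C6 and C8 unassigned) | C=C(Cl)C[C@]1(C(=O)OC)CC[C@H](O[Si](C)(C)C(C)(C)C)[C@@](C)(C(=O)OC)[C@H]1C(C(=O)OC)C1(O)C=C(OCC)CC1 | intermediate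
16 | cyclopentenone: 3-oxocyclopent-1-enyl group on C6, 2-chloroallyl on C10 (C6 epimers) | C=C(Cl)C[C@]1(C(=O)OC)CC[C@H](O[Si](C)(C)C(C)(C)C)[C@@](C)(C(=O)OC)[C@H]1C(C(=O)OC)C1=CC(=O)CC1 | intermediate
17 | bromomethyl ketone: 3-bromo-2-oxopropyl group on C10 (C6 epimers) | BrCC(=O)C[C@]1(C(=O)OC)CC[C@H](O[Si](C)(C)C(C)(C)C)[C@@](C)(C(=O)OC)[C@H]1C(C(=O)OC)C1=CC(=O)CC1 | intermediate
18 | silyloxydiene: 3-(tert-butyldimethylsilyloxy)cyclopenta-1,3-dienyl group on C6 (not isolated; C6 epimers) | BrCC(=O)C[C@]1(C(=O)OC)CC[C@H](O[Si](C)(C)C(C)(C)C)[C@@](C)(C(=O)OC)[C@H]1C(C(=O)OC)C1=CC(O[Si](C)(C)C(C)(C)C)=CC1 | intermediate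
19 | tetracyclic (4+3) adduct: 11-oxo, C15=C16 tert-butyldimethylsilyl enol ether, 3β-OTBS, trimethyl ester; C8, C9 and C13 as in the target (C6 epimers) | CC(C)(C)[Si](C)(C)OC1=C[C@]23C[C@H]1CC(=O)[C@H]2[C@]1(C(=O)OC)CC[C@H](O[Si](C)(C)C(C)(C)C)[C@@](C)(C(=O)OC)[C@H]1C3C(=O)OC | intermediate
20 | C11 tosylhydrazone of 19 (not isolated; C6 epimers) | CC(C)(C)[Si](C)(C)OC1=C[C@]23C[C@H]1CC(=NNS(=O)(=O)c4ccc(C)cc4)[C@H]2[C@]1(C(=O)OC)CC[C@H](O[Si](C)(C)C(C)(C)C)[C@@](C)(C(=O)OC)[C@H]1C3C(=O)OC | intermediate
21 | deoxygenated silyl enol ether: C11 methylene, C15=C16 silyl enol ether (C6 epimers) | CC(C)(C)[Si](C)(C)OC1=C[C@]23C[C@H]1CC[C@H]2[C@]1(C(=O)OC)CC[C@H](O[Si](C)(C)C(C)(C)C)[C@@](C)(C(=O)OC)[C@H]1C3C(=O)OC | intermediate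
22 | nor-ketone triester: 16-oxo-17-nor, 6β ester, 3β-OTBS | O=C1C[C@]23C[C@H]1CC[C@H]2[C@]1(C(=O)OC)CC[C@H](O[Si](C)(C)C(C)(C)C)[C@@](C)(C(=O)OC)[C@H]1[C@@H]3C(=O)OC | intermediate
23 | silyl-protected trimethyl ester of the target: 3β-OTBS; C7, C19 and C20 methyl esters | C=C1C[C@]23C[C@H]1CC[C@H]2[C@]1(C(=O)OC)CC[C@H](O[Si](C)(C)C(C)(C)C)[C@@](C)(C(=O)OC)[C@H]1[C@@H]3C(=O)OC | intermediate
24 | trimethyl ester of the target: 3β-OH; C7, C19 and C20 methyl esters | C=C1C[C@]23C[C@H]1CC[C@H]2[C@]1(C(=O)OC)CC[C@H](O)[C@@](C)(C(=O)OC)[C@H]1[C@@H]3C(=O)OC | intermediate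
25 | target gibberellin: ent-3α-hydroxygibberell-16-ene-7,19,20-trioic acid (3β-hydroxy in the face convention of the remark) | C=C1C[C@]23C[C@H]1CC[C@H]2[C@]1(C(=O)O)CC[C@H](O)[C@@](C)(C(=O)O)[C@H]1[C@@H]3C(=O)O | target

Total step count: 17. Longest linear sequence: 17 steps, from methyl benzoate 1 to the target 25.

Steps most likely to fail

Step 12 (key step). Three processes may go wrong: silylation or deprotonation at the wrong site (the bromo ketone, or the γ-hydrogen on C6) instead of selective α′-dienol ether formation; intermolecular alkylation of the electron-rich diene by the cation instead of cycloaddition; and reaction through the compact transition state or on the other diene face, which would scramble C9 or the sense of C8 and C13, while C9 also stays epimerisable through the C11 ketone. The fallback sets out from 17 and comes back to the route at 19; it replaces base-mediated ionisation of a bromide by Lewis-acid ionisation of an acetal, with both enol ethers formed deliberately beforehand. Kornblum oxidation of 17 (DMSO, NaHCO3) should give the α-keto aldehyde F1, which trimethyl orthoformate and pyridinium tosylate in MeOH should convert into the keto dimethyl acetal F2. Excess TBSOTf and Et3N then silylate both ketones, the keto acetal enolising toward C9 as 1,1-dimethoxyacetone does, to give the bis(silyl) ether F3. Catalytic TMSOTf in CH2Cl2 at −78 °C ionises one methoxy group to a 1-methoxy-2-silyloxyallyl cation, which should undergo the same intramolecular (4+3) cycloaddition to give the 12-methoxy 11-ketone F4. SmI2 in THF/MeOH then removes the α-methoxy group and returns 19.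

Step 6. The risk is poor or reversed facial selectivity at C5, if the nucleophile prefers the face anti to the C10 ester (polar control) over the face anti to the 2-chloroallyl group. The fallback sets out from 5 and comes back to the route at 10; it reverses the order of bond formation at C5, so that the same intrinsic bias becomes productive when hydrogen is delivered last. Conjugate addition of 8 to 5 under catalytic TBSOTf should give the silyl enol ether F5, with no need for control at C5. Saegusa–Ito oxidation with Pd(OAc)2 should give the C5-substituted enone F6, α-iodination with iodine and pyridine the iodoenone F7, and methoxycarbonylation (Pd(OAc)2, PPh3, CO, MeOH, Et3N) the tetrasubstituted alkylidene β-keto ester F8. Conjugate reduction with [(Ph3P)CuH]6 then delivers hydride to C5 anti to the C10 ester and returns 10 after protonation.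

Step 10. The risk is reversible addition (retro-aldol) or simple proton transfer when the hindered C6 enolate meets the vinylogous ester, which would return 13 unchanged. The fallback sets out from 13 and comes back to the route at 16 directly, replacing carbonyl addition by cross-coupling, and it makes no new compound. The zinc enolate of 13 (LiN(SiMe3)2, then ZnCl2) is coupled with 3-bromocyclopent-2-en-1-one under Pd(dba)2/P(t-Bu)3 in THF, a Negishi-type α-alkenylation of a Reformatsky-type enolate.

Further compounds
F1 | step 12 | α-keto aldehyde: 2,3-dioxopropyl group on C10, otherwise as 17 | O=CC(=O)C[C@]1(C(=O)OC)CC[C@H](O[Si](C)(C)C(C)(C)C)[C@@](C)(C(=O)OC)[C@H]1C(C(=O)OC)C1=CC(=O)CC1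
F2 | step 12 | keto dimethyl acetal: 3,3-dimethoxy-2-oxopropyl group on C10, otherwise as 17 | COC(OC)C(=O)C[C@]1(C(=O)OC)CC[C@H](O[Si](C)(C)C(C)(C)C)[C@@](C)(C(=O)OC)[C@H]1C(C(=O)OC)C1=CC(=O)CC1
F3 | step 12 | bis(silyl) ether: C9=C11 silyl enol ether with C12 dimethyl acetal, and ring D silyloxydiene | COC(OC)C(O[Si](C)(C)C(C)(C)C)=C[C@]1(C(=O)OC)CC[C@H](O[Si](C)(C)C(C)(C)C)[C@@](C)(C(=O)OC)[C@H]1C(C(=O)OC)C1=CC(O[Si](C)(C)C(C)(C)C)=CC1
F4 | step 12 | 12-methoxy 11-ketone: 12-methoxy analogue of 19 (C12 and C6 unassigned) | CC(C)(C)[Si](C)(C)OC1=C[C@]23C[C@H]1C(OC)C(=O)[C@H]2[C@]1(C(=O)OC)CC[C@H](O[Si](C)(C)C(C)(C)C)[C@@](C)(C(=O)OC)[C@H]1C3C(=O)OC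
F5 | step 6 | tert-butyldimethylsilyl enol ether of the conjugate adduct of 8 and 5 (C5 unassigned) | C=C(Cl)C[C@]1(C(=O)OC)CCC(O[Si](C)(C)C(C)(C)C)=CC1CC(=O)OC
F6 | step 6 | methyl 1-(2-chloroallyl)-2-(2-methoxy-2-oxoethyl)-4-oxocyclohex-2-ene-1-carboxylate, C10 as in 5 | C=C(Cl)C[C@]1(C(=O)OC)CCC(=O)C=C1CC(=O)OC
F7 | step 6 | 3-iodo derivative of F6 | C=C(Cl)C[C@]1(C(=O)OC)CCC(=O)C(I)=C1CC(=O)OC
F8 | step 6 | dimethyl 1-(2-chloroallyl)-2-(2-methoxy-2-oxoethyl)-4-oxocyclohex-2-ene-1,3-dicarboxylate, C10 as in 5 | C=C(Cl)C[C@]1(C(=O)OC)CCC(=O)C(C(=O)OC)=C1CC(=O)OC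
F0 | step 10 | none | none
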